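The runs were computed with made-up constants; the scatter is artificial.

Slowness was where I began: in the amber run the sum of target and over-reaction product stood at 55.7% at 4.00 h and at 57.6% at 10.0 h, while target kept sliding into over-reaction product.

| setting | violet | amber | teal | autumn | winter | dawn | summer |
|---|---|---|---|---|---|---|---|
| starting material | 20 mM | 20 mM | 20 mM | 20 mM | 20 mM | 20 mM (fed, over 8.00 h) | 20 mM |
| reagent | 80 mM | 80 mM | 80 mM | 80.0 mM (fed, over 8.00 h) | 80.0 mM | 80.0 mM | 80.0 mM |
| initiator | 0.20 mM | 0.10 mM | 0.40 mM | 0.20 mM | 0.20 mM | 0.20 mM | 0.20 mM |
| remark | run made earlier | run made earlier | run made earlier | a stirred flask in which reagent is dosed at a steady rate over 8.00 h without added volume, worked up at 10 h | a closed flask charged with all of it at once and left for 10 h | all but starting material at the start; starting material goes in evenly over 8.00 h, the run ends at 10 h | one stirred flow tank at steady state, fed with the mixture as stated, mean residence time 10 h |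
| time |  |  |  | 10 h | 10 h | 10 h |  |

| run | time / h | target / % | over-reaction product / % |
|---|---|---|---|
| violet | 0.833 | 32.7 | 1.7 |
| violet | 2.00 | 52.3 | 13.5 |
| violet | 4.00 | 39.8 | 25.1 |
| violet | 6.00 | 28.6 | 33.6 |
| amber | 0.833 | 19.9 | 0.8 |
| amber | 2.00 | 43.4 | 8.6 |
| amber | 4.00 | 35.8 | 19.9 |
| amber | 10.0 | 14.4 | 43.2 |
| teal | 1.33 | 61.4 | 7.7 |
| teal | 4.00 | 43.8 | 28.8 |
| teal | 6.00 | 30.0 | 40.5 |
| teal | 10.0 | 17.2 | 53.8 |

(standard deviation of a reading: 1 percentage point)

- percent here means starting material units held: one ended chains or homo dimer counts as two
- the stated concentrations are those of everything mixed, before any reaction; amounts are the same in each set-up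
- the numbers in the tables scatter with a standard deviation of 1 percentage point
- what may be going on: 2 first chain carrier -> ended chains; starting material + second chain carrier -> released group + first chain carrier; first chain carrier -> ended carrier; reagent + first chain carrier -> target + second chain carrier; starting material + initiating radical -> capped initiator + first chain carrier; target -> over-reaction product; 2 starting material -> homo dimer; initiator -> 2 initiating radical
- the feed brings no volume worth counting
- the earlier runs were made in a closed, stirred flask

- the set-up with the highest share of target in all that became target or over-reaction product, at the outlet or at the end ("none" if the first two lie within 2 percentage points) (autumn / winter / dawn / summer / none)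
- share of target in all that became target or over-reaction product, at the outlet or at the end, autumn
- share of target in all that became target or over-reaction product, at the outlet or at the end, winter
- share of target in all that became target or over-reaction product, at the outlet or at the end, dawn
- share of target in all that became target or over-reaction product, at the outlet or at the end, summer

From those amber readings I took k = 0.152 h⁻¹, the first-order loss constant of target, the rate at which target decays once no more forms. Target that has aged for a given time then keeps the share exp(−k × age). Winter is violet's charge, so I aged violet's last share from 6.00 h to 10 h and got 25.1%. If dawn forms target evenly during its feed and then holds it to the end, the average of that decay over the feed, times the decay of the hold, gives 42.7%. Summer, a tank, keeps one over one plus k times the residence time of 10 h, which is 39.7%. Autumn, with reagent trickling in, I could only bracket, between winter's 25.1% and dawn's 42.7%.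

The weak link was dawn's evenness, which needs the chain to consume starting material as it arrives, at a low c starting material. Amber eased my doubt, as a reading: its rate of forming target and over-reaction product was 0.248 h⁻¹ of the charge at first and 0.268 h⁻¹ next, although starting material was falling, so the order in c starting material looked near zero. With half of dawn's initiator, that rate was still twice dawn's feed of 0.125 h⁻¹. So I put dawn above summer, by 3 percentage points.

The forecast named dawn, with autumn 32%, winter 25%, dawn 43% (“if initiator lasts”) and summer 40%.

The flask gave dawn: autumn 32.2%, winter 25.1%, dawn 43.1%, summer 40.0%. In dawn the highest c starting material was 0.0358 mM, against a charge of 20 mM.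

    2 first chain carrier → ended chains (k = 1.00 × 10⁶ M⁻¹ s⁻¹)
    starting material + second chain carrier → released group + first chain carrier (k = 1.90 × 10⁵ M⁻¹ s⁻¹)
    first chain carrier → ended carrier (k = 1.60 min⁻¹)
    reagent + first chain carrier → target + second chain carrier (k = 95000 M⁻¹ min⁻¹)
    starting material + initiating radical → capped initiator + first chain carrier (k = 1.90 × 10⁵ M⁻¹ s⁻¹)
    target → over-reaction product (k = 0.00250 min⁻¹)
    2 starting material → homo dimer (k = 0.440 M⁻¹ min⁻¹)
    initiator → 2 initiating radical (k = 1.90 × 10⁻⁴ min⁻¹)

Put to use once more, k turns autumn's share into an effective age of target of 7.46 h.

Autumn with 20 mM of reagent, if its target formed evenly over the feed, comes out by k, reckoned as for dawn, at 42.7%. The computed flask gives 42.2%.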